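**Plan**

- Retrosynthesis: the C6–O acyl bond of the vanillate is cut first and the C6 carbinol is taken back to a ketone. The C1–C5 bond of the hydroazulene is then cut and C1 rejoined to C6, giving a cis-decalin 5,6-diol 5-mesylate. In that decalin C8=C9 (metathesis), C6–OH and C6–C7 (enolate chemistry) and C1–C10 (conjugate allylation) are cut back to a 4-silyloxy enone made from (S)-terpinen-4-ol.
- Feature that allows the key step: the trans C1–C5 ring fusion next to the oxygenated C6. A C6 carbonyl beside a C5 methine that carries C1 is what a shift of C1 from C6 to C5 leaves behind in a six-six precursor (ring A C1–C6; ring B C6, C7, C8, C9, C10, C1); ring A shrinks to the cyclopentane C1–C5 and ring B grows to the cycloheptene C5–C10 plus C1.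
- Forward order: ring A is the terpene ring. C1 receives allyl and C6 receives methallyl and then hydroxyl on a C5 ketone. Ring B is closed by ring-closing metathesis, C5 is reduced and mesylated, and the 1,2-shift builds the five-seven skeleton. Desilylation, directed C6 reduction, esterification and phenol release finish the target.
- Stereochemistry: C4 is the terpinen-4-ol stereocentre. C1 comes from axial conjugate allylation anti to the pseudoaxial C4 silyloxy group, and the C6 carbinol of the decalin from enolate hydroxylation anti to the pseudoaxial C1 allyl group. C5 comes from axial hydride attack and is then inverted stereospecifically in the shift (5α-H). C6 of the target comes from hydride delivered by the C4 hydroxyl.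
- Convention: daucane numbering is used for every intermediate (C1 methyl-bearing carbon, C2, C3, C4 isopropyl carbinol, C5, C6, C7, C8 methyl-bearing, C9, C10); β is the face that carries the C4 oxygen.

Key step: step 11

Assumption: (S)-(+)-terpinen-4-ol is used as the single enantiomer (material of lower enantiomeric purity would be upgraded before step 1), because C4 is the only source of absolute configuration.

Step 1
Reactants: 1 (S)-terpinen-4-ol
Product: 2 (S)-terpinen-4-yl triethylsilyl ether
Conditions: Et3SiOTf, 2,6-lutidine, CH2Cl2, 0 °C
Reagents that add atoms: triethylsilyl trifluoromethanesulfonate, CC[Si](CC)(CC)OS(=O)(=O)C(F)(F)F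
Why: Silyl triflate/2,6-lutidine silylation is the standard way to cap a hindered tertiary alcohol; C4 is not touched, and the triethylsilyl ether stays a non-participating group through the enolate chemistry and the later 1,2-shift.

Step 2
Reactants: 2 (S)-terpinen-4-yl triethylsilyl ether
Product: 3 C1–C6 epoxide of 2 (both epoxide diastereomers)
Conditions: mCPBA, NaHCO3, CH2Cl2, 0 °C
Reagents that add atoms: 3-chloroperoxybenzoic acid, O=C(OO)c1cccc(Cl)c1
Why: Prilezhaev epoxidation of the electron-rich trisubstituted C1=C6 olefin; either epoxide diastereomer serves, because C1 and C6 both return to sp2 in step 4.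

Step 3
Reactants: 3 C1–C6 epoxide
Product: 6 tertiary C1 allylic alcohol with C5=C6 olefin (both C1 epimers), via hydroxy selenide 4 (not isolated), via selenoxide 5 (not isolated)
Conditions: PhSeSePh, NaBH4, EtOH, 78 °C; then THF, 30% aq. H2O2, 0 °C to rt
Reagents that add atoms: none
Why: Epoxide-to-allylic-alcohol transposition by selenolate opening and selenoxide syn-elimination: the selenolate attacks the secondary C6 by SN2, and the selenoxide can eliminate only towards C5 because C1 carries no hydrogen, so the C5=C6 olefin with a tertiary C1 hydroxyl results from either epoxide.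

Step 4
Reactants: 6 tertiary C1 allylic alcohol
Product: 9 (R)-3-methyl-6-(propan-2-yl)-6-(triethylsilyloxy)cyclohex-2-en-1-one, via tertiary chromate ester 7 (not isolated), via transposed chromate ester 8 (not isolated)
Conditions: pyridinium chlorochromate [C5H5NH][CrO3Cl], NaOAc, 4 Å molecular sieves, CH2Cl2, rt
Reagents that add atoms: pyridinium chlorochromate, [O-][Cr](=O)(=O)Cl.c1cc[nH+]cc1
Why: Babler–Dauben oxidative transposition: the tertiary allylic chromate ester rearranges by [3,3] shift to C5 and is oxidised there to the C5 ketone of the C6=C1 enone (the carbonyl oxygen comes from the chromate); only the C1 hydroxyl can react because the C4 oxygen is silylated, and the acetate buffer protects the allylic silyl ether from ionisation.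

Step 5
Reactants: 9 enone
Product: 11 C1-allyl ketone (allyl α and methyl β at C1), via trimethylsilyl enol ether 10 (not isolated)
Conditions: CH2=CHCH2MgBr, CuBr·SMe2, Me3SiCl, THF, −78 °C; then 1 M HCl, THF, 0 °C
Reagents that add atoms: allylmagnesium bromide, C=CC[Mg]Br
Why: Me3SiCl-accelerated conjugate addition of an allylcopper reagent to a β,β-disubstituted cyclohexenone; the enone half-chair holds the C4 silyloxy group pseudoaxial and the isopropyl group pseudoequatorial, and antiparallel attack at C1 then takes place on the α face, anti to the C4 oxygen, so the new quaternary centre carries allyl α and methyl β.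

Step 6
Reactants: 11 C1-allyl ketone
Product: 13 C6-methallyl ketone (both C6 epimers), via lithium enolate 12 (not isolated)
Conditions: LiN(iPr)2, THF, −78 °C; then CH2=C(CH3)CH2Br, DMPU, −78 to 0 °C
Reagents that add atoms: 3-bromo-2-methylprop-1-ene, C=C(C)CBr
Why: Kinetic enolate alkylation with an allylic bromide; C6 is the only enolisable position because C4 is quaternary, and the configuration formed at C6 does not matter because the centre is enolised again in step 7.

Step 7
Reactants: 13 C6-methallyl ketone
Product: 15 monocyclic ketol with 6β-hydroxyl and 6α-methallyl, via sodium enolate 14 (not isolated)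
Conditions: NaN(SiMe3)2, THF, −78 to −40 °C; then 2-(phenylsulfonyl)-3-phenyloxaziridine, −78 °C; aq. NH4Cl
Reagents that add atoms: 2-(phenylsulfonyl)-3-phenyloxaziridine, O=S(=O)(c1ccccc1)N1OC1c1ccccc1
Why: Davis oxaziridine hydroxylation of a tetrasubstituted ketone enolate; in the enolate half-chair the C1 allyl group is pseudoaxial on the α face (C4 silyloxy pseudoaxial β, isopropyl and C1 methyl pseudoequatorial), so the oxidant reaches C6 through the chair-like transition state from the β face, anti to that allyl group, placing the hydroxyl cis to the C1 methyl and the C4 oxygen and the methallyl group cis to the allyl group.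

Step 8
Reactants: 15 monocyclic ketol
Product: 16 cis-fused bicyclic ketol (ring B closed with C8=C9)
Conditions: second-generation Grubbs catalyst RuCl2(=CHPh)(PCy3)(H2IMes) (5 mol%), CH2Cl2, 40 °C
Reagents that add atoms: none
Why: Ring-closing metathesis of the cis-disposed allyl (monosubstituted) and methallyl (1,1-disubstituted) olefins closes ring B as a cyclohexene with the trisubstituted C8=C9 bond and releases ethylene; no stereocentre is formed, the cis ring fusion being fixed by steps 5 and 7.

Step 9
Reactants: 16 cis-fused bicyclic ketol
Product: 17 cis-decalin 5β,6β-diol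
Conditions: NaBH4, MeOH/THF, −20 °C to rt
Reagents that add atoms: none
Why: Borohydride reduction of an α-hydroxy ketone under non-chelating conditions; in the ring A chair with isopropyl equatorial the C4 and C6 oxygens are both axial on the β face, so hydride adds along the axial trajectory from the α face, anti to both C–O bonds (Felkin–Anh polar control reinforced by the bulk of the silyl ether), and the new C5 hydroxyl ends equatorial and β, cis to its two oxygen neighbours.

Step 10
Reactants: 17 cis-decalin 5β,6β-diol
Product: 18 cis-decalin 5,6-diol 5-mesylate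
Conditions: MeSO2Cl, Et3N, CH2Cl2, −10 °C
Reagents that add atoms: methanesulfonyl chloride, CS(=O)(=O)Cl
Why: Mesylation through sulfene differentiates the secondary C5 hydroxyl from the tertiary C6 hydroxyl; the cis relation of the two C–O bonds forbids epoxide closure, so the hydroxy mesylate can be handled.

Step 11
Reactants: 18 cis-decalin 5,6-diol 5-mesylate
Product: 20 trans-fused 4β-(triethylsilyloxy)dauc-8-en-6-one, via diethylaluminium alkoxide 19 (not isolated)
Conditions: Et3Al (2.5 equiv), CH2Cl2, −78 to 0 °C; then aq. KNaC4H4O6 (potassium sodium tartrate)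
Reagents that add atoms: none
Why: Et3Al turns the tertiary C6 hydroxyl into the aluminium alkoxide 19 and, as a Lewis acid, loosens the C5–OMs bond; the C6–C1 σ bond, antiperiplanar to the equatorial mesylate, then shifts from C6 to C5 as the sulfonate leaves and the C6–O bond becomes the carbonyl. This is the organoaluminium-promoted semipinacol rearrangement of a 1,2-diol monosulfonate, the classical way to turn a hydronaphthalene into a hydroazulene. The single new bond C1–C5 closes both rings: the cyclopentane C1–C2–C3–C4–C5 arises by contraction of ring A (C6 is extruded) and the cycloheptenone C5–C6–C7–C8–C9–C10–C1 by one-carbon expansion of ring B (C5 is inserted), both through the same suprafacial 1,2-alkyl shift and not through a chain cyclisation. C5 is the only new stereocentre and is formed with inversion, C1 arriving on the face opposite the β-mesylate, so that H5 ends α and trans to the C1 methyl, while the migrating C1 keeps its configuration and C6 loses its own. The step needs C1 to migrate in preference to C3 (from C4), to C7 and to attack by the C6 oxygen: in the ring A chair with isopropyl equatorial only the C6–C1 and C4–C3 bonds are antiperiplanar to the leaving group, the silyl ether at C4 cannot supply the push a C3 shift would need, C7 and the axial C6 oxygen are gauche, and the cis-diol geometry excludes backside attack by oxygen. The weakly basic aluminium alkoxide is preferred to a potassium alkoxide because it should not pass the silyl group between the syn-axial C4 and C6 oxygens, epimerise C5 or move the C8=C9 olefin into conjugation.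

Step 12
Reactants: 20 trans-fused 4β-(triethylsilyloxy)dauc-8-en-6-one
Product: 21 4β-hydroxydauc-8-en-6-one
Conditions: HF·pyridine, pyridine, THF, 0 °C to rt
Reagents that add atoms: none
Why: Fluoride cleavage of the tertiary silyl ether with buffered HF·pyridine, which is not basic enough to cause retro-aldol opening at C4–C5, C5 epimerisation or migration of the C8=C9 olefin into conjugation, and not acidic enough to dehydrate the tertiary alcohol.

Step 13
Reactants: 21 4β-hydroxydauc-8-en-6-one
Product: 23 jaeschkeanadiol (dauc-8-ene-4β,6α-diol), via alkoxyborohydride 22 (not isolated)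
Conditions: Me4NBH(OAc)3, MeCN/AcOH (1:1), −20 °C to rt
Reagents that add atoms: none
Why: Evans–Saksena hydroxyl-directed reduction: the C4 hydroxyl exchanges an acetate on boron and the resulting alkoxyborohydride delivers hydride intramolecularly to the β face of the C6 carbonyl, on which the C4 oxygen lies, so the new hydroxyl is formed α, anti to the C4 hydroxyl, against the steric bias of the ketone.

Step 14
Reactants: 24 vanillic acid
Product: 25 3-methoxy-4-(pivaloyloxy)benzoic acid
Conditions: NaOH (2 equiv), H2O/THF, 0 °C, Me3CCOCl; then HCl to pH 2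
Reagents that add atoms: pivaloyl chloride, CC(C)(C)C(=O)Cl
Why: Schotten–Baumann acylation of the phenoxide of vanillic acid; the hindered pivalate masks the phenol and, unlike an acetate, should not transfer its acyl group during the DMAP-catalysed coupling.

Step 15
Reactants: 23 jaeschkeanadiol; 25 3-methoxy-4-(pivaloyloxy)benzoic acid
Product: 27 jaeschkeanadiol 6-O-[3-methoxy-4-(pivaloyloxy)benzoate], via O-acylisourea 26 (not isolated)
Conditions: DCC, DMAP (0.2 equiv), CH2Cl2, 0 °C to rt
Reagents that add atoms: none
Why: Steglich esterification through the O-acylisourea and the acylpyridinium ion; only the secondary C6 hydroxyl is acylated, the tertiary C4 hydroxyl being too hindered, and the C6 configuration is retained because its C–O bond is not broken.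

Step 16
Reactants: 27 jaeschkeanadiol 6-O-[3-methoxy-4-(pivaloyloxy)benzoate]
Product: 28 teferin
Conditions: pyrrolidine (5 equiv), CH2Cl2, rt
Reagents that add atoms: none
Why: Aminolysis of the aryl pivalate, an activated phenolic ester, by pyrrolidine; the aroate of the hindered secondary alcohol and the tertiary alcohol are left untouched.

**Compound list**

1 | (S)-terpinen-4-ol, (S)-4-methyl-1-(propan-2-yl)cyclohex-3-en-1-ol | CC1=CC[C@](O)(C(C)C)CC1 | starting material
2 | (S)-terpinen-4-yl triethylsilyl ether | CC1=CC[C@](O[Si](CC)(CC)CC)(C(C)C)CC1 | intermediate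
3 | C1–C6 epoxide of 2 (both epoxide diastereomers, C4 unchanged) | CC12OC1C[C@](O[Si](CC)(CC)CC)(C(C)C)CC2 | intermediate
4 | hydroxy selenide: tertiary C1 alcohol, C6 phenylselanyl, trans (diastereomers from both epoxides) | CC1(O)C([Se]c2ccccc2)C[C@](O[Si](CC)(CC)CC)(C(C)C)CC1 | intermediate (not isolated)
5 | selenoxide of 4 | CC1(O)C([Se](=O)c2ccccc2)C[C@](O[Si](CC)(CC)CC)(C(C)C)CC1 | intermediate (not isolated)
6 | 1-methyl-4-(propan-2-yl)-4-(triethylsilyloxy)cyclohex-2-en-1-ol: tertiary C1 alcohol, C5=C6 olefin, both C1 epimers, C4 as in 1 | CC1(O)C=C[C@](O[Si](CC)(CC)CC)(C(C)C)CC1 | intermediate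
7 | chlorochromate ester of the C1 hydroxyl of 6 | CC1(O[Cr](=O)(=O)Cl)C=C[C@](O[Si](CC)(CC)CC)(C(C)C)CC1 | intermediate (not isolated)
8 | allylically transposed chlorochromate ester (chromium on the C5 oxygen, C1=C6 olefin) | CC1=CC(O[Cr](=O)(=O)Cl)[C@](O[Si](CC)(CC)CC)(C(C)C)CC1 | intermediate (not isolated)
9 | (R)-3-methyl-6-(propan-2-yl)-6-(triethylsilyloxy)cyclohex-2-en-1-one (C5 ketone, C6=C1 olefin) | CC1=CC(=O)[C@](O[Si](CC)(CC)CC)(C(C)C)CC1 | intermediate
10 | trimethylsilyl enol ether (C5=C6) of 11 | C=CC[C@@]1(C)CC[C@@](O[Si](CC)(CC)CC)(C(C)C)C(O[Si](C)(C)C)=C1 | intermediate (not isolated)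
11 | 3-allyl-3-methyl-6-(propan-2-yl)-6-(triethylsilyloxy)cyclohexan-1-one, allyl trans (α) and methyl cis (β) to the C4 silyloxy group | C=CC[C@@]1(C)CC[C@@](O[Si](CC)(CC)CC)(C(C)C)C(=O)C1 | intermediate
12 | lithium enolate (C5–O, C5=C6) of 11 | C=CC[C@@]1(C)CC[C@@](O[Si](CC)(CC)CC)(C(C)C)C(O[Li])=C1 | intermediate (not isolated)
13 | C6-(2-methylallyl) derivative of 11, both C6 epimers | C=CC[C@@]1(C)CC[C@@](O[Si](CC)(CC)CC)(C(C)C)C(=O)C1CC(C)=C | intermediate
14 | sodium enolate of 13 | C=CC[C@@]1(C)CC[C@@](O[Si](CC)(CC)CC)(C(C)C)C(O[Na])=C1CC(C)=C | intermediate (not isolated)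
15 | monocyclic ketol: C5 ketone, tertiary 6β-hydroxyl (cis to C1 methyl and C4 silyloxy), 6α-methallyl cis to the 1α-allyl group | C=CC[C@@]1(C)CC[C@@](O[Si](CC)(CC)CC)(C(C)C)C(=O)[C@@]1(O)CC(C)=C | intermediate
16 | cis-fused bicyclic ketol: ring A C1–C6, ring B C6–C10 plus C1 with C8=C9; 6β-OH, 1β-CH3, 4β-OSiEt3, 4α-isopropyl, C5 ketone | O[C@]12CC(C)=CC[C@@]1(C)CC[C@@](O[Si](CC)(CC)CC)(C(C)C)C2=O | intermediate
17 | cis-decalin 5β,6β-diol (4β-OSiEt3, 1β-CH3, C8=C9) | O[C@]12CC(C)=CC[C@@]1(C)CC[C@@](O[Si](CC)(CC)CC)(C(C)C)[C@@H]2O | intermediate
18 | cis-decalin 5,6-diol 5-mesylate (5β-OMs equatorial, free tertiary 6β-OH, 4β-OSiEt3) | O[C@]12CC(C)=CC[C@@]1(C)CC[C@@](O[Si](CC)(CC)CC)(C(C)C)[C@@H]2OS(C)(=O)=O | intermediate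
19 | diethylaluminium C6 alkoxide of 18 | CC[Al](CC)O[C@]12CC(C)=CC[C@@]1(C)CC[C@@](O[Si](CC)(CC)CC)(C(C)C)[C@@H]2OS(C)(=O)=O | intermediate (not isolated)
20 | trans-fused 4β-(triethylsilyloxy)dauc-8-en-6-one (1β-CH3, 5α-H, 4α-isopropyl) | O=C1CC(C)=CC[C@@]2(C)CC[C@@](O[Si](CC)(CC)CC)(C(C)C)[C@H]12 | intermediate
21 | 4β-hydroxydauc-8-en-6-one (1β-CH3, 5α-H) | O=C1CC(C)=CC[C@@]2(C)CC[C@@](O)(C(C)C)[C@H]12 | intermediate
22 | tetramethylammonium diacetoxy(alkoxy)borohydride of 21, boron on the C4 oxygen | O=C1CC(C)=CC[C@@]2(C)CC[C@@](O[BH-](OC(C)=O)OC(C)=O)(C(C)C)[C@H]12.C[N+](C)(C)C | intermediate (not isolated)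
23 | jaeschkeanadiol, dauc-8-ene-4β,6α-diol (1β-CH3, 5α-H) | O[C@H]1CC(C)=CC[C@@]2(C)CC[C@@](O)(C(C)C)[C@H]12 | intermediate
24 | vanillic acid | COc1cc(C(=O)O)ccc1O | starting material
25 | 3-methoxy-4-(pivaloyloxy)benzoic acid | COc1cc(C(=O)O)ccc1OC(=O)C(C)(C)C | intermediate
26 | O-acylisourea from 25 and DCC | COc1cc(C(=O)OC(=NC2CCCCC2)NC2CCCCC2)ccc1OC(=O)C(C)(C)C | intermediate (not isolated)
27 | jaeschkeanadiol 6-O-[3-methoxy-4-(pivaloyloxy)benzoate] | COc1cc(C(=O)O[C@H]2CC(C)=CC[C@@]3(C)CC[C@@](O)(C(C)C)[C@H]23)ccc1OC(=O)C(C)(C)C | intermediate
28 | teferin, jaeschkeanadiol 6-O-vanillate | COc1cc(C(=O)O[C@H]2CC(C)=CC[C@@]3(C)CC[C@@](O)(C(C)C)[C@H]23)ccc1O | target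

**Step count and risks**

Total: 16 steps. Longest linear sequence: 15 steps (steps 1–13, 15 and 16, from 1).

Steps most likely to fail:

Step 7. The oxidant may be steered to the α face of the tetrasubstituted enolate, because the pseudoaxial C4 silyloxy group lies 1,3 to C6 on the β face. The hindered methine may also enolise incompletely, or the silyl group may slip from the C4 oxygen to the enolate oxygen. Any of these erodes or inverts the C6 configuration on which ring B closure and the chair geometry of step 11 depend. The fallback sets out from 11 and returns at 15; it introduces the two C6 substituents in the opposite order, so that carbon and not oxygen arrives last. Hydroxylation of the C6 methylene of 11 (NaN(SiMe3)2, Davis oxaziridine) should give the secondary C6 ketol F1. Chloromethyl methyl ether and iPr2NEt should convert it into the methoxymethyl ether F2. Enolisation with LiN(iPr)2 followed by 3-bromo-2-methylprop-1-ene should give the C6-quaternary methoxymethyl ether F3, the methallyl group now taking the face the oxidant took in the failed step and the oxygen being left β. Me2BBr in CH2Cl2 at −78 °C should then free the tertiary hydroxyl and give 15.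

Step 9. Hydride may approach the C5 carbonyl from the β face (equatorial attack) if the axial C10 methylene screens the α face more than the two axial C–O bonds screen the β face. That would give the axial 5α-alcohol, whose mesylate is antiperiplanar to the C6 oxygen and would close to an epoxide instead of rearranging. The fallback sets out from 16 and returns at 17; it replaces kinetic hydride delivery by thermodynamic control and makes no new compound (entry F0). Meerwein–Ponndorf–Verley equilibration with Al(OiPr)3 in iPrOH/toluene at 80 °C should converge on the equatorial 5β-alcohol, which is free of the 1,3-diaxial contact with C10 and can hydrogen-bond to both cis oxygens.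

Step 11. The aluminium alkoxide may not rearrange cleanly. Silyl transfer from the C4 to the C6 oxygen would unmask a C4 alkoxide and open the competing contraction by C3 migration. A ring A conformer of the cis-decalin with the mesylate axial would favour elimination over the shift. The fallback sets out from 15 and returns at 20; it carries out the same C1 shift before ring B exists and forms the seven-membered ring by metathesis instead of ring expansion. NaBH4 reduction of 15 should give the monocyclic cis-5,6-diol F4, and MeSO2Cl/Et3N its C5 mesylate F5. Et3Al should then move C1 from C6 to C5 in the conformationally freer monocycle and give the acylcyclopentane F6, in which C5 carries the C6 ketone with its methallyl chain. Ring-closing metathesis of the allyl and methallyl olefins of F6 with the second-generation Grubbs catalyst RuCl2(=CHPh)(PCy3)(H2IMes) should close the cycloheptenone and give 20.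

**Further compounds**

F1 | step 7 | secondary C6 ketol from 11 (either C6 epimer) | C=CC[C@@]1(C)CC[C@@](O[Si](CC)(CC)CC)(C(C)C)C(=O)C1O
F2 | step 7 | methoxymethyl ether of F1 | C=CC[C@@]1(C)CC[C@@](O[Si](CC)(CC)CC)(C(C)C)C(=O)C1OCOC
F3 | step 7 | C6-quaternary methoxymethyl ether (6β-OCH2OCH3, 6α-methallyl) | C=CC[C@@]1(C)CC[C@@](O[Si](CC)(CC)CC)(C(C)C)C(=O)[C@@]1(OCOC)CC(C)=C
F0 | step 9 | none | none
F4 | step 11 | monocyclic cis-5β,6β-diol from 15 | C=CC[C@@]1(C)CC[C@@](O[Si](CC)(CC)CC)(C(C)C)[C@H](O)[C@@]1(O)CC(C)=C
F5 | step 11 | C5 mesylate of F4 | C=CC[C@@]1(C)CC[C@@](O[Si](CC)(CC)CC)(C(C)C)[C@H](OS(C)(=O)=O)[C@@]1(O)CC(C)=C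
F6 | step 11 | acylcyclopentane: cyclopentane C1–C5 with 1α-allyl, 1β-methyl, 4β-silyloxy, 4α-isopropyl and a C5 3-methylbut-3-enoyl group cis to the C1 methyl | C=CC[C@@]1(C)CC[C@@](O[Si](CC)(CC)CC)(C(C)C)[C@@H]1C(=O)CC(C)=C
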